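The route rests on cutting the C4'–O8 aryl ether bond of dioxane ring B. C4' of ring A, the carbon bearing O8, is para to C1', so a formyl group at C1' (later the propenol side chain) activates a fluoride at C4' toward the C8 alkoxide. One SNAr closure forms ring B and carries both stereocentres unchanged into the cis-(7S,8R) benzodioxane. The precursor is the erythro (7S,8R) C7 aryl ether, obtained by phenoxide opening of a (2R,3R) Sharpless epoxy alcohol at benzylic C7. Its C8 hydroxyl is free, O9 is tritylated and the ring C phenols are allyl ethers, so O8 is the only nucleophile.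

Key step: step 9

Assumption: lignan numbering is used (ring C aryl on C7, C8 bears C9H2OH; ring A carries the side chain at C1', O7 at C3', O8 at C4', OMe at C5'); allyl = prop-2-en-1-yl, Tr = triphenylmethyl.

Remark on protecting groups: aryl silyl ethers would not survive NaH in DMF or hot phenoxide, so ring C is carried as a bis(allyl) ether. O9 is capped as a non-migrating trityl ether before ring closure, and the formyl group stays masked as a dioxolane until the C7–O7 bond is in place.

Step 1
Reactants: 1 4-fluoro-3-methoxybenzaldehyde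
Product: 2 2-(4-fluoro-3-methoxyphenyl)-1,3-dioxolane
Conditions: HOCH2CH2OH (3 equiv), TsOH·H2O (2 mol%), toluene, reflux, Dean–Stark
Reagents that add atoms: ethylene glycol, OCCO
Why: Acid-catalysed acetalisation with azeotropic removal of water should convert the formyl group into a 1,3-dioxolane that is inert to the borylation catalyst, to alkaline peroxide and to the phenoxide chemistry of step 7.

Step 2
Reactants: 2 2-(4-fluoro-3-methoxyphenyl)-1,3-dioxolane
Product: 4 5-(1,3-dioxolan-2-yl)-2-fluoro-3-methoxyphenol, via aryl pinacolboronate 3 (not isolated)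
Conditions: [Ir(OMe)(cod)]2 (1.5 mol%), 4,4'-di-tert-butyl-2,2'-bipyridine (3 mol%), B2pin2 (0.6 equiv), THF, 70 °C; then 30% H2O2, 2 M NaOH, 0 °C → rt; NH4Cl to pH 7
Reagents that add atoms: bis(pinacolato)diboron, CC1(C)OB(OC1(C)C)B1OC(C)(C)C(C)(C)O1 (boron of 3); hydrogen peroxide, OO (phenol oxygen of 4)
Why: Iridium-catalysed aromatic C–H borylation is governed by sterics and accepts a C–H whose only ortho neighbour is fluorine, so of the three ring C–H bonds only C5–H should react (C2–H lies between two substituents and C6–H beside the dioxolanyl group), and alkaline peroxide oxidation of the C–B bond in the same flask should give the phenol at that position with the acetal intact.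

Step 3
Reactants: 5 3,4-dihydroxy-5-methoxybenzaldehyde
Product: 6 3,4-bis(allyloxy)-5-methoxybenzaldehyde
Conditions: allyl bromide (2.5 equiv), K2CO3 (3 equiv), DMF, 50 °C
Reagents that add atoms: allyl bromide, C=CCBr
Why: Williamson O-alkylation of both phenoxides should give the bis(allyl) ether, a catechol protection that withstands hydride, hydroxide, phenoxide and NaH and is removed at the end by zerovalent palladium without acid or hydrogen.

Step 4
Reactants: 6 3,4-bis(allyloxy)-5-methoxybenzaldehyde; 7 ethyl (triphenylphosphoranylidene)acetate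
Product: 8 ethyl (E)-3-[3,4-bis(allyloxy)-5-methoxyphenyl]prop-2-enoate
Conditions: 7 (1.2 equiv), toluene, 80 °C
Reagents that add atoms: none
Why: Wittig olefination with the ester-stabilised ylide should give the E-enoate, the geometry following from reversible oxaphosphetane formation with stabilised ylides.

Step 5
Reactants: 8 ethyl (E)-3-[3,4-bis(allyloxy)-5-methoxyphenyl]prop-2-enoate
Product: 9 (E)-3-[3,4-bis(allyloxy)-5-methoxyphenyl]prop-2-en-1-ol
Conditions: i-Bu2AlH (2.5 equiv), CH2Cl2, −78 °C → 0 °C; aq. potassium sodium tartrate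
Reagents that add atoms: none
Why: DIBAL-H at low temperature reduces the conjugated ester in 1,2-fashion to the E-allylic alcohol and leaves the aryl allyl ethers untouched.

Step 6
Reactants: 9 (E)-3-[3,4-bis(allyloxy)-5-methoxyphenyl]prop-2-en-1-ol
Product: 10 [(2R,3R)-3-[3,4-bis(allyloxy)-5-methoxyphenyl]oxiran-2-yl]methanol
Conditions: Ti(OiPr)4 (10 mol%), D-(−)-diethyl tartrate (12 mol%), t-BuOOH (2 equiv, in decane), 4 Å MS, CH2Cl2, −20 °C
Reagents that add atoms: tert-butyl hydroperoxide, CC(C)(C)OO
Why: Sharpless asymmetric epoxidation should epoxidise only the alkene of the titanium-bound allylic alcohol, the D-(−)-tartrate ligand directing oxygen to the face that gives the (2R,3R) trans epoxy alcohol and so fixing both future stereocentres, while the isolated allyl ether alkenes do not react.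

Step 7
Reactants: 10 [(2R,3R)-3-[3,4-bis(allyloxy)-5-methoxyphenyl]oxiran-2-yl]methanol; 4 5-(1,3-dioxolan-2-yl)-2-fluoro-3-methoxyphenol
Product: 12 3-{[(1S,2R)-1-[3,4-bis(allyloxy)-5-methoxyphenyl]-2,3-dihydroxypropyl]oxy}-4-fluoro-5-methoxybenzaldehyde, via dioxolane diol 11 (not isolated)
Conditions: 4 (2.0 equiv), NaOH (1.0 equiv), t-BuOH/H2O, 65 °C; then 1 M HCl, THF, rt
Reagents that add atoms: water, O (formyl oxygen set free on acetal hydrolysis)
Why: Ring opening of a trans-3-arylglycidol by a phenoxide is a known SN2 process that takes place at the benzylic carbon with inversion (C3 of 10 becomes C7 with S configuration, C2 keeps its oxygen and becomes 8R, hence the erythro ether), the phenol/phenoxide buffer keeping the glycidol hydroxyl protonated so that Payne rearrangement is held back, and the acidic second stage is a plain acetal hydrolysis that releases the formyl group.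

Step 8
Reactants: 12 3-{[(1S,2R)-1-[3,4-bis(allyloxy)-5-methoxyphenyl]-2,3-dihydroxypropyl]oxy}-4-fluoro-5-methoxybenzaldehyde
Product: 13 3-{[(1S,2R)-1-[3,4-bis(allyloxy)-5-methoxyphenyl]-2-hydroxy-3-(trityloxy)propyl]oxy}-4-fluoro-5-methoxybenzaldehyde
Conditions: TrCl (1.2 equiv), Et3N (2 equiv), DMAP (10 mol%), CH2Cl2, rt
Reagents that add atoms: trityl chloride, ClC(c1ccccc1)(c1ccccc1)c1ccccc1
Why: Tritylation is selective for the primary hydroxyl on steric grounds, so the hindered secondary C8 hydroxyl should stay free, and a trityl ether cannot migrate to O8 under base.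

Step 9
Reactants: 13 3-{[(1S,2R)-1-[3,4-bis(allyloxy)-5-methoxyphenyl]-2-hydroxy-3-(trityloxy)propyl]oxy}-4-fluoro-5-methoxybenzaldehyde
Product: 14 (2R,3S)-3-[3,4-bis(allyloxy)-5-methoxyphenyl]-8-methoxy-2-[(trityloxy)methyl]-2,3-dihydro-1,4-benzodioxine-6-carbaldehyde (cis; 7S,8R in lignan numbering)
Conditions: NaH (1.2 equiv), DMF, 0 °C → rt
Reagents that add atoms: none
Why: The sodium alkoxide at O8 adds to C4', which is para to the formyl-bearing C1', to give a Meisenheimer anion whose charge is spread over C3', C5', C1' and the formyl oxygen, and loss of fluoride restores the arene (addition–elimination SNAr). The closest known reaction type is the intramolecular O-arylation of a para-formyl aryl fluoride by a tethered alkoxide, as used to make 1,4-benzodioxanes and chromans. Ring B closes as a six-membered ring through O8–C4' bond formation, formally 6-exo-trig when the C4'=C5' π bond outside the new ring is taken as the acceptor. No stereocentre is created: the bonds at C7 and C8 are not touched, so the erythro (7S,8R) precursor is carried with retention at both centres into the cis-(7S,8R) ring. The step needs chemoselectivity for O8 over O9 and site selectivity for C4' over C3'; the non-migrating trityl ether on O9 leaves O8 as the only alkoxide, and ipso attack at C3' (the Smiles path) is not activated because C3' is meta to the formyl group. The formyl group thus serves twice, as the activator here and as the handle for the side chain in step 10.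

Step 10
Reactants: 14 (2R,3S)-3-[3,4-bis(allyloxy)-5-methoxyphenyl]-8-methoxy-2-[(trityloxy)methyl]-2,3-dihydro-1,4-benzodioxine-6-carbaldehyde; 7 ethyl (triphenylphosphoranylidene)acetate
Product: 16 ethyl (E)-3-[(2R,3S)-3-[3,4-bis(allyloxy)-5-methoxyphenyl]-2-(hydroxymethyl)-8-methoxy-2,3-dihydro-1,4-benzodioxin-6-yl]prop-2-enoate, via trityl enoate 15 (not isolated)
Conditions: 7 (1.1 equiv), CH2Cl2, 40 °C; then EtOH, TsOH·H2O (0.3 equiv), rt
Reagents that add atoms: none
Why: Wittig olefination of the aryl aldehyde with the stabilised ylide should give the E-enoate, and acid-catalysed solvolysis of the trityl ether in ethanol (through the trityl cation, trapped as ethyl trityl ether) then frees the C9 hydroxyl without touching the ester, the allyl ethers or the benzylic C7–O bond.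

Step 11
Reactants: 16 ethyl (E)-3-[(2R,3S)-3-[3,4-bis(allyloxy)-5-methoxyphenyl]-2-(hydroxymethyl)-8-methoxy-2,3-dihydro-1,4-benzodioxin-6-yl]prop-2-enoate
Product: 17 (E)-3-[(2R,3S)-3-[3,4-bis(allyloxy)-5-methoxyphenyl]-2-(hydroxymethyl)-8-methoxy-2,3-dihydro-1,4-benzodioxin-6-yl]prop-2-en-1-ol
Conditions: i-Bu2AlH (4 equiv), CH2Cl2, −78 °C; aq. potassium sodium tartrate
Reagents that add atoms: none
Why: DIBAL-H reduction of the enoate in 1,2-fashion should give the E-allylic alcohol, the extra equivalents allowing for the free C9 hydroxyl, with no stereocentre or ether affected.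

Step 12
Reactants: 17 (E)-3-[(2R,3S)-3-[3,4-bis(allyloxy)-5-methoxyphenyl]-2-(hydroxymethyl)-8-methoxy-2,3-dihydro-1,4-benzodioxin-6-yl]prop-2-en-1-ol
Product: 18 (E)-3-[(2R,3S)-3-(3,4-dihydroxy-5-methoxyphenyl)-2-(hydroxymethyl)-8-methoxy-2,3-dihydro-1,4-benzodioxin-6-yl]prop-2-en-1-ol (CNP0174261.1; cis, 7S,8R)
Conditions: Pd(PPh3)4 (5 mol%), morpholine (6 equiv), degassed THF, rt
Reagents that add atoms: none
Why: Palladium-catalysed deallylation (Tsuji–Trost type) should proceed by oxidative addition of zerovalent palladium into each aryl allyl ether to give a π-allyl complex and the phenoxide, morpholine capturing the allyl group, whereas the free allylic alcohol and the ethers of ring B are not ionised under these neutral conditions, so the cis stereocentres are not at risk.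

Compound list
1 | 4-fluoro-3-methoxybenzaldehyde | COc1cc(C=O)ccc1F | starting material
2 | 2-(4-fluoro-3-methoxyphenyl)-1,3-dioxolane | COc1cc(C2OCCO2)ccc1F | intermediate
3 | 2-[5-(1,3-dioxolan-2-yl)-2-fluoro-3-methoxyphenyl]-4,4,5,5-tetramethyl-1,3,2-dioxaborolane (formed in the flask, not isolated) | COc1cc(C2OCCO2)cc(B3OC(C)(C)C(C)(C)O3)c1F | intermediate
4 | 5-(1,3-dioxolan-2-yl)-2-fluoro-3-methoxyphenol | COc1cc(C2OCCO2)cc(O)c1F | intermediate
5 | 3,4-dihydroxy-5-methoxybenzaldehyde | COc1cc(C=O)cc(O)c1O | starting material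
6 | 3,4-bis(allyloxy)-5-methoxybenzaldehyde | COc1cc(C=O)cc(OCC=C)c1OCC=C | intermediate
7 | ethyl (triphenylphosphoranylidene)acetate | CCOC(=O)C=P(c1ccccc1)(c1ccccc1)c1ccccc1 | starting material
8 | ethyl (E)-3-[3,4-bis(allyloxy)-5-methoxyphenyl]prop-2-enoate | CCOC(=O)/C=C/c1cc(OC)c(OCC=C)c(OCC=C)c1 | intermediate
9 | (E)-3-[3,4-bis(allyloxy)-5-methoxyphenyl]prop-2-en-1-ol | OC/C=C/c1cc(OC)c(OCC=C)c(OCC=C)c1 | intermediate
10 | [(2R,3R)-3-[3,4-bis(allyloxy)-5-methoxyphenyl]oxiran-2-yl]methanol | OC[C@H]1O[C@@H]1c1cc(OC)c(OCC=C)c(OCC=C)c1 | intermediate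
11 | (2R,3S)-3-[3,4-bis(allyloxy)-5-methoxyphenyl]-3-[5-(1,3-dioxolan-2-yl)-2-fluoro-3-methoxyphenoxy]propane-1,2-diol (erythro; formed in the flask, not isolated) | COc1cc([C@H](Oc2cc(C3OCCO3)cc(OC)c2F)[C@H](O)CO)cc(OCC=C)c1OCC=C | intermediate
12 | 3-{[(1S,2R)-1-[3,4-bis(allyloxy)-5-methoxyphenyl]-2,3-dihydroxypropyl]oxy}-4-fluoro-5-methoxybenzaldehyde (erythro; 7S,8R) | COc1cc([C@H](Oc2cc(C=O)cc(OC)c2F)[C@H](O)CO)cc(OCC=C)c1OCC=C | intermediate
13 | 3-{[(1S,2R)-1-[3,4-bis(allyloxy)-5-methoxyphenyl]-2-hydroxy-3-(trityloxy)propyl]oxy}-4-fluoro-5-methoxybenzaldehyde (erythro; 7S,8R; precursor of the key step) | COc1cc([C@H](Oc2cc(C=O)cc(OC)c2F)[C@H](O)COC(c3ccccc3)(c3ccccc3)c3ccccc3)cc(OCC=C)c1OCC=C | intermediate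
14 | (2R,3S)-3-[3,4-bis(allyloxy)-5-methoxyphenyl]-8-methoxy-2-[(trityloxy)methyl]-2,3-dihydro-1,4-benzodioxine-6-carbaldehyde (cis; 7S,8R) | COc1cc([C@@H]2Oc3cc(C=O)cc(OC)c3O[C@@H]2COC(c4ccccc4)(c4ccccc4)c4ccccc4)cc(OCC=C)c1OCC=C | intermediate
15 | ethyl (E)-3-[(2R,3S)-3-[3,4-bis(allyloxy)-5-methoxyphenyl]-8-methoxy-2-[(trityloxy)methyl]-2,3-dihydro-1,4-benzodioxin-6-yl]prop-2-enoate (formed in the flask, not isolated) | COc1cc([C@@H]2Oc3cc(/C=C/C(=O)OCC)cc(OC)c3O[C@@H]2COC(c4ccccc4)(c4ccccc4)c4ccccc4)cc(OCC=C)c1OCC=C | intermediate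
16 | ethyl (E)-3-[(2R,3S)-3-[3,4-bis(allyloxy)-5-methoxyphenyl]-2-(hydroxymethyl)-8-methoxy-2,3-dihydro-1,4-benzodioxin-6-yl]prop-2-enoate | COc1cc([C@@H]2Oc3cc(/C=C/C(=O)OCC)cc(OC)c3O[C@@H]2CO)cc(OCC=C)c1OCC=C | intermediate
17 | (E)-3-[(2R,3S)-3-[3,4-bis(allyloxy)-5-methoxyphenyl]-2-(hydroxymethyl)-8-methoxy-2,3-dihydro-1,4-benzodioxin-6-yl]prop-2-en-1-ol | COc1cc([C@@H]2Oc3cc(/C=C/CO)cc(OC)c3O[C@@H]2CO)cc(OCC=C)c1OCC=C | intermediate
18 | (E)-3-[(2R,3S)-3-(3,4-dihydroxy-5-methoxyphenyl)-2-(hydroxymethyl)-8-methoxy-2,3-dihydro-1,4-benzodioxin-6-yl]prop-2-en-1-ol (CNP0174261.1) | COc1cc([C@@H]2Oc3cc(/C=C/CO)cc(OC)c3O[C@@H]2CO)cc(O)c1O | target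

Total step count: 12 steps (steps 2, 7 and 10 each run two operations in one flask).
Longest linear sequence: 10 steps (5 → 18, steps 3 to 12); the ring A branch (steps 1 and 2) joins at step 7.

Steps most likely to fail

Step 9. The hindered secondary alkoxide may add only slowly to a carbon flanked by two ortho oxygen substituents. If heating is then needed, hydride transfer from the alkoxide to the formyl group or expulsion of the aryloxide from C7 could take over. The fallback makes the same C4'–O8 bond by palladium-catalysed intramolecular C–O coupling of an aryl bromide, which needs no Meisenheimer intermediate and also keeps C8 intact. It sets out from 10. Commercial 4-bromo-3,5-dimethoxybenzaldehyde would be mono-demethylated (BBr3, 1 equiv, CH2Cl2, −78 °C → 0 °C; the substrate is symmetrical, so no regiochemical question arises) to 4-bromo-3-hydroxy-5-methoxybenzaldehyde F1. Its phenoxide would open 10 under the buffer conditions of step 7 to give 4-bromo-3-{[(1S,2R)-1-[3,4-bis(allyloxy)-5-methoxyphenyl]-2,3-dihydroxypropyl]oxy}-5-methoxybenzaldehyde F2. Tritylation as in step 8 would give the O9 trityl ether F3. Buchwald–Hartwig etherification (Pd(OAc)2, 2-(di-tert-butylphosphino)-1,1'-binaphthyl, Cs2CO3, toluene, 70 °C) would then close ring B with retention, and the route is rejoined at 14.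

Step 7. Under basic aqueous conditions the epoxy alcohol may undergo Payne rearrangement followed by phenoxide attack at C9, some attack may occur at C8, or partial ionisation at C7 may leak threo isomer. The fallback removes the free hydroxyl before the opening. It sets out from 10, which would be tritylated (TrCl, Et3N, DMAP, CH2Cl2) to (2R,3R)-2-[3,4-bis(allyloxy)-5-methoxyphenyl]-3-[(trityloxy)methyl]oxirane F4. Payne rearrangement is then impossible and C8 is shielded by the trityloxymethyl group. Opening with 4 under anhydrous conditions (Cs2CO3, DMF, 80 °C) should give (2R,3S)-3-[3,4-bis(allyloxy)-5-methoxyphenyl]-3-[5-(1,3-dioxolan-2-yl)-2-fluoro-3-methoxyphenoxy]-1-(trityloxy)propan-2-ol F5. The aryl fluoride stays inert because the formyl group is still masked. Aqueous HCl in THF would then cleave both the dioxolane and the trityl ether, and the route is rejoined at 12.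

Step 2. Borylation may stray to C6–H beside the acetal or go on to a second borylation, and part of the acetal may be lost during the oxidative work-up. The fallback replaces catalytic C–H borylation by deprotonative metalation ortho to fluorine, the most acidic ring position. It sets out from 2. Lithium 2,2,6,6-tetramethylpiperidide would be added to a mixture of 2 and B(OiPr)3 in THF at −78 °C, so that the aryllithium is trapped as it forms, to give lithium [5-(1,3-dioxolan-2-yl)-2-fluoro-3-methoxyphenyl]tri(propan-2-yloxy)borate F6. This would be oxidised in the same flask with H2O2 and NaOH, and the route is rejoined at 4.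

Further compounds
F1 | step 9 | 4-bromo-3-hydroxy-5-methoxybenzaldehyde | COc1cc(C=O)cc(O)c1Br
F2 | step 9 | 4-bromo-3-{[(1S,2R)-1-[3,4-bis(allyloxy)-5-methoxyphenyl]-2,3-dihydroxypropyl]oxy}-5-methoxybenzaldehyde | COc1cc([C@H](Oc2cc(C=O)cc(OC)c2Br)[C@H](O)CO)cc(OCC=C)c1OCC=C
F3 | step 9 | 4-bromo-3-{[(1S,2R)-1-[3,4-bis(allyloxy)-5-methoxyphenyl]-2-hydroxy-3-(trityloxy)propyl]oxy}-5-methoxybenzaldehyde | COc1cc([C@H](Oc2cc(C=O)cc(OC)c2Br)[C@H](O)COC(c3ccccc3)(c3ccccc3)c3ccccc3)cc(OCC=C)c1OCC=C
F4 | step 7 | (2R,3R)-2-[3,4-bis(allyloxy)-5-methoxyphenyl]-3-[(trityloxy)methyl]oxirane | C(OC[C@H]1O[C@@H]1c1cc(OC)c(OCC=C)c(OCC=C)c1)(c1ccccc1)(c1ccccc1)c1ccccc1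
F5 | step 7 | (2R,3S)-3-[3,4-bis(allyloxy)-5-methoxyphenyl]-3-[5-(1,3-dioxolan-2-yl)-2-fluoro-3-methoxyphenoxy]-1-(trityloxy)propan-2-ol | COc1cc([C@H](Oc2cc(C3OCCO3)cc(OC)c2F)[C@H](O)COC(c3ccccc3)(c3ccccc3)c3ccccc3)cc(OCC=C)c1OCC=C
F6 | step 2 | lithium [5-(1,3-dioxolan-2-yl)-2-fluoro-3-methoxyphenyl]tri(propan-2-yloxy)borate | [Li+].COc1cc(C2OCCO2)cc([B-](OC(C)C)(OC(C)C)OC(C)C)c1F
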